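Follow the L that is left.

| setting | Tuesday's | Monday's | flask |
|---|---|---|---|
| L | 0.71 M | 1.1 M | 0.51 M |
| J | 0.663 M | 0.663 M | 0.663 M |
| remark | run made earlier | run made earlier |  |
| time |  |  | 8.0 h |
| volume of the second phase over the first |  |  | 0.50 |

- Tuesday's (time / h: X / %, L / %): 0.500: 0.7, 99.4; 1.50: 4.0, 97.2; 3.00: 8.4, 91.0; 5.00: 13.1, 85.7; 6.00: 14.1, 82.7
- Monday's (time / h: X / %, L / %): 1.33: 2.8, 97.0; 2.50: 5.6, 93.3; 4.00: 10.6, 88.4; 5.00: 12.0, 85.9; 6.00: 13.9, 84.0

(each reading ± 0.5 percentage points)

- what is said of X includes G
- in the second phase: J, G; everything else is in the first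
- charges count per volume of the first phase; a concentration in a rate is the amount of a species over the volume of its own phase; every rate counts per litre of the first phase
- on the list of suspects stand: 2 D -> Q; D <-> J; L + D -> X; X <-> G; X -> Z
- the earlier runs hold the two phases in the same ratio of volumes as the flask asked about

1. how much X and G together there is at 8.0 h, in percent of the L charged
2. part of the L charged that has reacted at 8.0 h

**Apparent constant.** I defined k as the logarithm of one over the fraction of L left, divided by the time. This is a pseudo-first-order constant, averaged from the start. Tuesday's last reading gives 0.0317 h⁻¹, and Monday's gives 0.0291 h⁻¹. Monday's charge of L is 1.55 times Tuesday's, yet k barely moves, so I read L's loss as close to first order.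

**Hand chain.** I carried Tuesday's k, the nearer charge, to the flask. At 8.0 h it leaves 77.6% of the L, so 22.4% has reacted. On Tuesday's last reading, X and G together made up 0.815 of the L lost, which gives 18.2%.

**Weak link.** Carrying k on for 2.00 h beyond the last reading supposes that D, L's suspected partner, stays at its mean level up to that reading.

**The forecast.** It gave 18% and 23%, noting that “The two earlier runs give nearly the same percent conversion despite very different L charges”. My reacted part lies a little below its figure.

**The result.** The flask gave 17.4% and 21.4%, and the forecast held.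

    2 D → Q (k = 0.250 M⁻¹ h⁻¹)
    D ⇌ J, rate k2*([D] - [J]/K2) per volume of the first phase (partition coefficient = 0.320, kL = 0.110 h⁻¹)
    L + D → X (k = 0.110 M⁻¹ h⁻¹)
    X ⇌ G, rate k4*([X] - [G]/K4) per volume of the first phase (partition coefficient = 4.90, kL = 1.00 h⁻¹)
    X → Z (k = 0.130 h⁻¹)

**Falling k.** The flask's L left, 79%, gives 0.0301 h⁻¹ over 8.0 h, against the 0.0317 h⁻¹ read on Tuesday. At 8.00 h the flask makes D at 0.212 of the rate at which it uses D, each step taken net, and D has fallen from 0.315 M at 4.00 h to 0.194 M. Read at 20 h, the same flask holds 0.0728 M of D, and its k is down to 0.0198 h⁻¹. Tuesday's k gives 53.0% of the L left at that time, and the flask has 67%.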